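**Retrosynthetic overview**
- The lactam ring (C13–C16, N) is attached last as a preformed unit: the C12–C13 bond comes from a Negishi coupling of a C12 alkylzinc with the N-Boc 4-triflyloxy-pyrrolinone 20; the acetate comes from the 6β-alcohol.
- The strategy rests on one feature: the C6–O and C9–O bonds of ring B (C5–C10) stand in a 1,4-relationship, joined through the C7–C8 unit. Both oxygens therefore come from one O2 molecule, added across C6 and C9 of the 6,8-diene 9 and then released by base as the 9α-hydroxy-Δ7-6-ketone 11.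
- C8 (8β-H) is then set by Li/NH3 and C6 (6β-O) by NaBH4.
- Diene 9 comes from (+)-sclareolide 1: acid methanolysis with dehydration to the Δ8 ester, reduction, silylation, allylic oxidation at C7 and a Shapiro reaction.
- Ring order: rings A and B (with C5 and C10) are taken intact from sclareolide; the dioxine ring of 10 is temporary; no further carbocycle is formed.

Key step: step 7

Remark: labdane numbering is used (ring A = C1–C5 and C10, ring B = C5–C10, side chain C11–C16 with C15 as the lactam carbonyl). α is the face opposite the C10 methyl group. All compounds keep the 5α-H, 10β-methyl trans-decalin of sclareolide.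

**Step 1**
Reactants: 1 (+)-sclareolide
Product: 2 methyl 13,14,15,16-tetranorlabd-8-en-12-oate
Conditions: conc. H2SO4, MeOH, 65 °C
Reagents that add atoms: methanol, CO
Why: Acid opens the tertiary lactone by alkyl–oxygen cleavage (E1 through the C8 cation) and the freed acid undergoes Fischer esterification; under the equilibrating acid the tetrasubstituted C8=C9 alkene should predominate, minor Δ7 and exocyclic isomers are removed on AgNO3-impregnated silica, and C5 and C10 are not touched.

**Step 2**
Reactants: 2 methyl 13,14,15,16-tetranorlabd-8-en-12-oate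
Product: 3 13,14,15,16-tetranorlabd-8-en-12-ol
Conditions: LiAlH4, THF, 0 °C
Reagents that add atoms: none
Why: LiAlH4 reduction of the ester to the primary alcohol; the isolated tetrasubstituted alkene is inert to hydride.

**Step 3**
Reactants: 3 13,14,15,16-tetranorlabd-8-en-12-ol
Product: 4 12-(tert-butyldimethylsilyloxy)-13,14,15,16-tetranorlabd-8-ene
Conditions: TBSCl, imidazole, DMF, rt
Reagents that add atoms: tert-butyldimethylsilyl chloride, CC(C)(C)[Si](C)(C)Cl
Why: Imidazole-promoted silyl ether formation at the primary alcohol; the TBS ether should withstand the chromium oxidation, MeLi, singlet oxygen, Li/NH3 and NaBH4 steps that follow.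

**Step 4**
Reactants: 4 12-(tert-butyldimethylsilyloxy)-13,14,15,16-tetranorlabd-8-ene
Product: 5 12-(tert-butyldimethylsilyloxy)-13,14,15,16-tetranorlabd-8-en-7-one
Conditions: CrO3, 3,5-dimethylpyrazole, CH2Cl2, −20 °C
Reagents that add atoms: chromium trioxide, O=[Cr](=O)=O
Why: Allylic oxidation by the CrO3–3,5-dimethylpyrazole complex; the ring methylene C7 is the accessible allylic site, whereas C11 is flanked by quaternary C10 and the silyloxy-bearing C12 and the C8 methyl is primary, so the conjugated 8-en-7-one should form.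

**Step 5**
Reactants: 5 12-(tert-butyldimethylsilyloxy)-13,14,15,16-tetranorlabd-8-en-7-one; 6 p-toluenesulfonyl hydrazide
Product: 7 (E)-tosylhydrazone of 5 (sulfonamide nitrogen on the C6 side)
Conditions: EtOH/THF, 4 Å molecular sieves, 60 °C, no added acid
Reagents that add atoms: none
Why: Condensation of the ketone with the sulfonyl hydrazide to the tosylhydrazone; the sulfonamide nitrogen should settle on the side of the less substituted C6, and mineral acid is left out so that the silyl ether stays.

**Step 6**
Reactants: 7 (E)-tosylhydrazone of 5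
Product: 9 12-(tert-butyldimethylsilyloxy)-13,14,15,16-tetranorlabda-6,8-diene, via 7-lithio-6,8-diene 8 (not isolated)
Conditions: MeLi (3 equiv), Et2O, 0 °C to rt; then H2O
Reagents that add atoms: none
Why: Shapiro reaction: after N–H deprotonation a second equivalent of MeLi removes the α′ hydrogen at C6 syn to the sulfonamide, loss of sulfinate and N2 gives the C7 vinyllithium, and water protonates it; the new C6=C7 bond joins C8=C9 in a homoannular diene, as is known for tosylhydrazones of cyclohexenones.

**Step 7**
Reactants: 9 12-(tert-butyldimethylsilyloxy)-13,14,15,16-tetranorlabda-6,8-diene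
Product: 11 9α-hydroxy-12-(tert-butyldimethylsilyloxy)-13,14,15,16-tetranorlabd-7-en-6-one, via 6α,9α-endoperoxide 10 (not isolated)
Conditions: O2, tetraphenylporphyrin (cat.), visible light, CH2Cl2, −20 °C; lamp off, then Et3N, 0 °C to rt
Reagents that add atoms: dioxygen, O=O
Why: Photosensitised singlet oxygen adds suprafacially across C6 and C9 of the cisoid ring-B diene in a [4+2] cycloaddition, the reaction type known for homoannular steroid dienes, and closes the transient 2,3-dioxabicyclo[2.2.2]octene 10 in one concerted ring closure. The C9 stereocentre is fixed by the face of attack: the axial methyl groups at C10 and C4 both project over the β face, so oxygen should enter from the open α face and leave C9 with oxygen α and the side chain β. Once irradiation is stopped, Et3N abstracts the bridgehead hydrogen at C6 (C9 carries none) and the O–O bond breaks in a Kornblum–DeLaMare fragmentation, giving the C6 ketone and the C9 tertiary alcohol while C7=C8 stays in place, so only one regiochemistry is possible. The step needs cycloaddition to outrun ene hydroperoxidation, which the locked s-cis diene and the low temperature favour, and it needs α-face selectivity, which the two β-axial methyls provide. The amine is withheld during irradiation because it quenches singlet oxygen.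

**Step 8**
Reactants: 11 9α-hydroxy-12-(tert-butyldimethylsilyloxy)-13,14,15,16-tetranorlabd-7-en-6-one
Product: 13 9α-hydroxy-12-(tert-butyldimethylsilyloxy)-13,14,15,16-tetranorlabdan-6-one (8β-H, 8α-methyl), via dilithium enolate-alkoxide 12 (not isolated)
Conditions: Li (3 equiv), NH3/THF, −78 °C, no added alcohol; then isoprene, solid NH4Cl
Reagents that add atoms: none
Why: Dissolving-metal (Birch-type) conjugate reduction: two electrons give the C8 carbanion/C6 enolate, C8 is protonated axially from the β face so that its methyl ends equatorial (8α) and avoids the 1,3-diaxial clash with the C10 methyl, and the enolate, which resists further reduction, is protonated at C7 only on quench; the hydroxyl proton is consumed in the process, so C9 is carried as a lithium alkoxide, a poor leaving group.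

**Step 9**
Reactants: 13 9α-hydroxy-12-(tert-butyldimethylsilyloxy)-13,14,15,16-tetranorlabdan-6-one
Product: 14 12-(tert-butyldimethylsilyloxy)-13,14,15,16-tetranorlabdane-6β,9α-diol
Conditions: NaBH4, MeOH, 0 °C
Reagents that add atoms: none
Why: Borohydride reduction of the ketone; the axial methyls at C4 and C10 block the β face, so hydride should add from the α face and give the axial 6β alcohol.

**Step 10**
Reactants: 14 12-(tert-butyldimethylsilyloxy)-13,14,15,16-tetranorlabdane-6β,9α-diol
Product: 15 6β-acetoxy-12-(tert-butyldimethylsilyloxy)-13,14,15,16-tetranorlabdan-9α-ol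
Conditions: Ac2O, DMAP, pyridine, 40 °C
Reagents that add atoms: acetic anhydride, CC(=O)OC(C)=O
Why: DMAP-catalysed acylation of the secondary alcohol; the tertiary C9 hydroxyl next to quaternary C10 is too hindered to be acetylated under these conditions.

**Step 11**
Reactants: 15 6β-acetoxy-12-(tert-butyldimethylsilyloxy)-13,14,15,16-tetranorlabdan-9α-ol
Product: 16 6β-acetoxy-13,14,15,16-tetranorlabdane-9α,12-diol
Conditions: HF·pyridine, pyridine/THF, 0 °C to rt
Reagents that add atoms: none
Why: Fluoride-mediated cleavage of the primary TBS ether under buffered conditions that leave the acetate and the tertiary alcohol alone and give no opening for acyl migration.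

**Step 12**
Reactants: 16 6β-acetoxy-13,14,15,16-tetranorlabdane-9α,12-diol
Product: 17 6β-acetoxy-12-iodo-13,14,15,16-tetranorlabdan-9α-ol
Conditions: I2, PPh3, imidazole, CH2Cl2, 0 °C
Reagents that add atoms: iodine, II
Why: Appel-type iodination: the primary alkoxyphosphonium ion is displaced by iodide in an SN2 reaction; the tertiary alcohol does not react at 0 °C, and closure to an oxetane (4-exo-tet) is slow.

**Step 13**
Reactants: 17 6β-acetoxy-12-iodo-13,14,15,16-tetranorlabdan-9α-ol
Product: 18 6β-acetoxy-12-iodo-9α-(trimethylsilyloxy)-13,14,15,16-tetranorlabdane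
Conditions: TMSOTf, 2,6-lutidine, CH2Cl2, −78 to 0 °C
Reagents that add atoms: trimethylsilyl trifluoromethanesulfonate, C[Si](C)(C)OS(=O)(=O)C(F)(F)F
Why: Silyl triflate silylation of the hindered tertiary alcohol with a non-nucleophilic base; the temporary TMS ether removes the only acidic proton before the organozinc reagent is made.

**Step 14**
Reactants: 19 tert-butyl 2,4-dioxopyrrolidine-1-carboxylate
Product: 20 tert-butyl 2-oxo-4-(trifluoromethylsulfonyloxy)-2,5-dihydro-1H-pyrrole-1-carboxylate
Conditions: Tf2O, Et3N, CH2Cl2, −78 °C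
Reagents that add atoms: trifluoromethanesulfonic anhydride, O=S(=O)(OS(=O)(=O)C(F)(F)F)C(F)(F)F
Why: O-Sulfonylation of the enol form of the tetramic acid gives the alkenyl triflate, a vinylogous acyl triflate that is activated for oxidative addition.

**Step 15**
Reactants: 18 6β-acetoxy-12-iodo-9α-(trimethylsilyloxy)-13,14,15,16-tetranorlabdane; 20 tert-butyl 2-oxo-4-(trifluoromethylsulfonyloxy)-2,5-dihydro-1H-pyrrole-1-carboxylate
Product: 22 N-Boc, 9-O-TMS derivative of the target (4-substituted tert-butyl 2-oxo-2,5-dihydro-1H-pyrrole-1-carboxylate joined to C12), via alkylzinc iodide 21 (not isolated)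
Conditions: Zn dust (BrCH2CH2Br, TMSCl activation), DMA, 35 °C; then 20, Pd(PPh3)4 (5 mol%), THF, rt
Reagents that add atoms: none
Why: Negishi coupling: zinc inserts into the primary C–I bond, the alkylzinc iodide transmetalates to the alkenylpalladium species formed from the triflate by oxidative addition to zerovalent palladium, and reductive elimination forms C12–C13; the acetate, silyl ether and carbamate are inert to the organozinc reagent.

**Step 16**
Reactants: 22 N-Boc, 9-O-TMS derivative of the target
Product: 23 target, 6β-acetoxy-9α-hydroxy-8α-methyl labdane carrying at C12 the 4-position of 1,5-dihydro-2H-pyrrol-2-one (CNP0546323.1)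
Conditions: TFA/CH2Cl2 (1:9), 0 °C; then aq. NaHCO3
Reagents that add atoms: none
Why: Acidolysis: the N-acyl carbamate loses isobutene and CO2, and the labile tertiary TMS ether is cleaved by the same acid and on aqueous work-up; low temperature and short exposure are chosen to spare the tertiary alcohol, the acetate and the unsaturated lactam.

**Compound list**
1 | (+)-sclareolide | C1C[C@@]2(C)OC(=O)C[C@@H]2[C@@]3(C)CCCC(C)(C)[C@H]13 | starting material
2 | methyl 13,14,15,16-tetranorlabd-8-en-12-oate | C1CC(C)=C(CC(=O)OC)[C@@]2(C)CCCC(C)(C)[C@H]12 | intermediate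
3 | 13,14,15,16-tetranorlabd-8-en-12-ol | C1CC(C)=C(CCO)[C@@]2(C)CCCC(C)(C)[C@H]12 | intermediate
4 | 12-(tert-butyldimethylsilyloxy)-13,14,15,16-tetranorlabd-8-ene | C1CC(C)=C(CCO[Si](C)(C)C(C)(C)C)[C@@]2(C)CCCC(C)(C)[C@H]12 | intermediate
5 | 12-(tert-butyldimethylsilyloxy)-13,14,15,16-tetranorlabd-8-en-7-one | C1C(=O)C(C)=C(CCO[Si](C)(C)C(C)(C)C)[C@@]2(C)CCCC(C)(C)[C@H]12 | intermediate
6 | p-toluenesulfonyl hydrazide | Cc1ccc(cc1)S(=O)(=O)NN | starting material
7 | (E)-tosylhydrazone of 5 | C1/C(=N\NS(=O)(=O)c3ccc(C)cc3)C(C)=C(CCO[Si](C)(C)C(C)(C)C)[C@@]2(C)CCCC(C)(C)[C@H]12 | intermediate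
8 | 7-lithio-12-(tert-butyldimethylsilyloxy)-13,14,15,16-tetranorlabda-6,8-diene | C1=C([Li])C(C)=C(CCO[Si](C)(C)C(C)(C)C)[C@@]2(C)CCCC(C)(C)[C@H]12 | intermediate
9 | 12-(tert-butyldimethylsilyloxy)-13,14,15,16-tetranorlabda-6,8-diene | C1=CC(C)=C(CCO[Si](C)(C)C(C)(C)C)[C@@]2(C)CCCC(C)(C)[C@H]12 | intermediate
10 | 6α,9α-epidioxy-12-(tert-butyldimethylsilyloxy)-13,14,15,16-tetranorlabd-7-ene | O1O[C@]2(CCO[Si](C)(C)C(C)(C)C)C(C)=C[C@H]1[C@H]3C(C)(C)CCC[C@]23C | intermediate
11 | 9α-hydroxy-12-(tert-butyldimethylsilyloxy)-13,14,15,16-tetranorlabd-7-en-6-one | O=C1C=C(C)[C@](O)(CCO[Si](C)(C)C(C)(C)C)[C@@]2(C)CCCC(C)(C)[C@H]12 | intermediate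
12 | dilithium C6-enolate, C9-alkoxide of 13 (8β-H) | [Li]OC1=C[C@@H](C)[C@](O[Li])(CCO[Si](C)(C)C(C)(C)C)[C@@]2(C)CCCC(C)(C)[C@H]12 | intermediate
13 | 9α-hydroxy-12-(tert-butyldimethylsilyloxy)-13,14,15,16-tetranorlabdan-6-one (8β-H) | O=C1C[C@@H](C)[C@](O)(CCO[Si](C)(C)C(C)(C)C)[C@@]2(C)CCCC(C)(C)[C@H]12 | intermediate
14 | 12-(tert-butyldimethylsilyloxy)-13,14,15,16-tetranorlabdane-6β,9α-diol | O[C@@H]1C[C@@H](C)[C@](O)(CCO[Si](C)(C)C(C)(C)C)[C@@]2(C)CCCC(C)(C)[C@H]12 | intermediate
15 | 6β-acetoxy-12-(tert-butyldimethylsilyloxy)-13,14,15,16-tetranorlabdan-9α-ol | CC(=O)O[C@@H]1C[C@@H](C)[C@](O)(CCO[Si](C)(C)C(C)(C)C)[C@@]2(C)CCCC(C)(C)[C@H]12 | intermediate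
16 | 6β-acetoxy-13,14,15,16-tetranorlabdane-9α,12-diol | CC(=O)O[C@@H]1C[C@@H](C)[C@](O)(CCO)[C@@]2(C)CCCC(C)(C)[C@H]12 | intermediate
17 | 6β-acetoxy-12-iodo-13,14,15,16-tetranorlabdan-9α-ol | CC(=O)O[C@@H]1C[C@@H](C)[C@](O)(CCI)[C@@]2(C)CCCC(C)(C)[C@H]12 | intermediate
18 | 6β-acetoxy-12-iodo-9α-(trimethylsilyloxy)-13,14,15,16-tetranorlabdane | CC(=O)O[C@@H]1C[C@@H](C)[C@](O[Si](C)(C)C)(CCI)[C@@]2(C)CCCC(C)(C)[C@H]12 | intermediate
19 | tert-butyl 2,4-dioxopyrrolidine-1-carboxylate | CC(C)(C)OC(=O)N1CC(=O)CC1=O | starting material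
20 | tert-butyl 2-oxo-4-(trifluoromethylsulfonyloxy)-2,5-dihydro-1H-pyrrole-1-carboxylate | CC(C)(C)OC(=O)N1CC(OS(=O)(=O)C(F)(F)F)=CC1=O | intermediate
21 | C12 alkylzinc iodide from 18 | CC(=O)O[C@@H]1C[C@@H](C)[C@](O[Si](C)(C)C)(CC[Zn]I)[C@@]2(C)CCCC(C)(C)[C@H]12 | intermediate
22 | N-Boc, 9-O-TMS derivative of the target | CC(=O)O[C@@H]1C[C@@H](C)[C@](O[Si](C)(C)C)(CCC3=CC(=O)N(C(=O)OC(C)(C)C)C3)[C@@]2(C)CCCC(C)(C)[C@H]12 | intermediate
23 | CNP0546323.1 (6β-acetoxy-9α-hydroxy labdane C13–C16 lactam) | CC(=O)O[C@@H]1C[C@@H](C)[C@](O)(CCC2=CC(=O)NC2)[C@@]2(C)CCCC(C)(C)[C@H]12 | target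

**Step count**
Total: 16 steps. Longest linear sequence: 15 steps (steps 1–13, 15, 16); step 14 prepares the coupling partner.

**Steps most likely to fail**

Step 7. Ene hydroperoxidation (hydrogen abstraction from C11, C17 or C5) may compete with the cycloaddition, the face selectivity may be incomplete, or the hindered endoperoxide may open slowly. The fallback sets out from enone 5 and avoids the diene altogether. Nucleophilic epoxidation (t-BuOOH, benzyltrimethylammonium hydroxide, THF) should deliver the peroxide anion to C9 from the α face, anti to the C10 methyl, and give 8α,9α-epoxy-12-(tert-butyldimethylsilyloxy)-13,14,15,16-tetranorlabdan-7-one F1. A Wharton transposition (N2H4·H2O, AcOH, MeOH) then moves the functionality with retention of the C9–O bond to 12-(tert-butyldimethylsilyloxy)-13,14,15,16-tetranorlabd-7-en-9α-ol F2. Allylic oxidation of the C6 methylene with t-BuOOH and catalytic dirhodium tetrakis(caprolactamate), Rh2(cap)4, should give the enone. A hexavalent chromium oxidant is avoided here because it would transpose the tertiary allylic alcohol back to 5. The route is rejoined at compound 11.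

Step 8. The C8 carbanion has its orbital aligned with the axial C9–O bond, so reductive expulsion of the C9 oxygen may compete with protonation; over-reduction of the ketone to the equatorial alcohol is the second danger. The fallback sets out from 11 and uses no electron-transfer reagent. Luche reduction (NaBH4, CeCl3·7H2O, MeOH, −78 °C) should add hydride from the α face and give 12-(tert-butyldimethylsilyloxy)-13,14,15,16-tetranorlabd-7-ene-6β,9α-diol F3. Hydrogen-atom-transfer hydrogenation (tris(dipivaloylmethanato)manganese, Mn(dpm)3, PhSiH3, t-BuOOH, i-PrOH, rt) then places a hydrogen atom on C7, and the tertiary C8 radical should take up the second hydrogen so as to give the thermodynamically preferred equatorial 8α-methyl. The route is rejoined at compound 14.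

Step 15. Zinc insertion may be slow, the organozinc may be lost by protonolysis or by β-hydride elimination after transmetalation, and the electrophilic triflate may decompose. The fallback sets out from iodide 18 and forms C12–C13 by radical conjugate addition instead of cross-coupling. A Giese reaction of 18 with tert-butyl 2-oxo-2,5-dihydro-1H-pyrrole-1-carboxylate (CC(C)(C)OC(=O)N1CC=CC1=O, commercial; (Me3Si)3SiH, AIBN, toluene, 80 °C) should give the saturated N-Boc 4-alkylpyrrolidin-2-one F4 as a mixture of C13 epimers. Enolisation of the imide-type lactam (LiHMDS, THF, −78 °C) and trapping with PhSeBr gives the C14 phenylselanyl lactam F5. Oxidation (H2O2, pyridine, CH2Cl2, 0 °C) and selenoxide syn-elimination, which can only run towards C13, restore the ring double bond. The route is rejoined at compound 22.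

**Further compounds**
F1 | step 7 | 8α,9α-epoxy-12-(tert-butyldimethylsilyloxy)-13,14,15,16-tetranorlabdan-7-one | C1C(=O)[C@@]3(C)O[C@@]3(CCO[Si](C)(C)C(C)(C)C)[C@@]2(C)CCCC(C)(C)[C@H]12
F2 | step 7 | 12-(tert-butyldimethylsilyloxy)-13,14,15,16-tetranorlabd-7-en-9α-ol | C1C=C(C)[C@](O)(CCO[Si](C)(C)C(C)(C)C)[C@@]2(C)CCCC(C)(C)[C@H]12
F3 | step 8 | 12-(tert-butyldimethylsilyloxy)-13,14,15,16-tetranorlabd-7-ene-6β,9α-diol | O[C@@H]1C=C(C)[C@](O)(CCO[Si](C)(C)C(C)(C)C)[C@@]2(C)CCCC(C)(C)[C@H]12
F4 | step 15 | N-Boc 4-alkylpyrrolidin-2-one Giese adduct (C13 epimers, 9-O-TMS, 6β-OAc) | CC(=O)O[C@@H]1C[C@@H](C)[C@](O[Si](C)(C)C)(CCC3CC(=O)N(C(=O)OC(C)(C)C)C3)[C@@]2(C)CCCC(C)(C)[C@H]12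
F5 | step 15 | C14 phenylselanyl derivative of F4 (mixture of diastereomers) | CC(=O)O[C@@H]1C[C@@H](C)[C@](O[Si](C)(C)C)(CCC3C([Se]c4ccccc4)C(=O)N(C(=O)OC(C)(C)C)C3)[C@@]2(C)CCCC(C)(C)[C@H]12
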